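**Amounts charged.** You have 0.330 M of reagent, all of it in the second phase, and starting material and protic impurity together can consume 0.450 M, more than the reagent can serve. So the reagent is the limiting reagent, and its ledger is the one to keep.

starting material 0.30 M; reagent in the second phase 0.330 M; protic impurity 0.150 M; time 30 s; volume of the second phase over the first 0.25

    reagent in the reaction phase ⇌ reagent in the second phase, rate k1*([reagent in the reaction phase] - [reagent in the second phase]/K1) per volume of the first phase (K1 = 1.7, k1 = 0.0115 s⁻¹)
    starting material + reagent in the reaction phase → target (k2 = 11.8 M⁻¹ s⁻¹)
    reagent in the reaction phase + target → over-reacted product (k3 = 4.79 M⁻¹ s⁻¹)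
    reagent in the reaction phase + protic impurity → quenched reagent (k4 = 2.83 M⁻¹ s⁻¹)
    starting material ⇌ dormant form (K5 = 2.3, k5 = 0.00358 s⁻¹)
    reagent in the reaction phase → decomposed reagent (k6 = 0.0127 s⁻¹)

- in the second phase: reagent in the second phase; everything else is in the first
- charges count per volume of the first phase; a concentration in a rate is the amount of a species over the volume of its own phase; every rate counts per litre of the first phase
- run time (flask): 30 s

1. the target standing at 30 s, as a percentage of the starting material charged
2. the change that raises the amount of target at 30 s, in percent of the starting material charged most ("none" if none brings more than 2 percentage points) (red / amber / none)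
3. amount of target at 30 s, in percent of the starting material charged, after red

**Opening entry.** With V1 the volume of the second phase over the first, and with the back-flow into the second phase neglected, the second-phase stock decays with time constant τ = K1·V1/k1 = 37.0 s. I neglect that back-flow since step 2 alone, with starting material as charged, halves the reagent in the reaction phase in 0.20 s, far faster than the crossing runs. The crossed amount C, the reagent delivered to the reaction phase by time t, is C = cBq(1 − exp(−t/τ)), with cBq the charge of reagent; it comes to 0.183 M at 30 s.

**Dividing C.** I divide C by pseudo-first-order coefficients taken midway. Starting material stands near 0.208 M, which gives 2.46 s⁻¹. Guessing target at C/3 gives 0.293 s⁻¹ for over-reaction. Protic impurity gives 0.424 s⁻¹, and decomposition 0.0127 s⁻¹.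

**Closing entries.** Target formation receives 0.141 M, over-reaction 0.0169 M, quenching 0.0243 M and decomposition 7.31 × 10⁻⁴ M. The books close at C. Target is 41.5 % of the charge, my figure for y. By this reckoning red delivers 0.265 M and amber 0.366 M, so I lean to amber, although its larger over-reaction entry stays unreckoned.

**The forecast.** It gives 40 %, amber and 48.5 %, its y slightly below mine, on the ground that “The reagent is consumed almost as soon as it crosses, so transfer limits the reaction”.

**The result.** The flask gives 40.0 %, amber and 49.0 %, with amber gaining 11 percentage points and red 8.9 points. The decomposition step and the way back from dormant form make no difference here.

**C reused.** In the flask, 44.5 % of the reagent remains in the second phase, so 0.183 M crossed, against C of 0.183 M. Of the target missing at 30 s, the transfer's drag accounts for a part, together with over-reaction: without the drag, target reaches 53.7 %. The neighbouring flask with 0.60 M of protic impurity keeps 44.5 % in the second phase, so 0.183 M crossed there, yet quenched reagent stands at 0.0638 M and target at 32.3 %.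

(The numbers of this flask were set for the occasion; the rest is arithmetic.)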